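**Retrosynthetic overview**

- Ring numbering: C1 = ring carbon bearing CO2Me, C2 = vinylic CH, C3/C4/C5 = carbinol carbons carrying acetate, (R)-2-methylbutanoate and (S)-3-methylpentanoate, C6 = CH2; the core is methyl shikimate (3R,4S,5R).
- Endgame: the three esters go on one at a time: C4 (Steglich), C3 (orthoacetate opening of the cis-3,4-diol), C5 (Mitsunobu inversion), back to methyl 3,4-O-isopropylidene-5-epi-shikimate 8.
- 8 is cut at C5–C6 and C1=C2: one flask joins lactol acid 5 with phosphonoacrylate 6 by decarboxylative radical addition (C5–C6), then closes the cyclohexene, the only ring made in the route, by intramolecular Horner–Wadsworth–Emmons olefination (C1=C2).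
- Enabling feature: the tetrahydrofuran ring of 5, whose ring oxygen is bonded to both the carboxyl-bearing carbon (future C5) and the hemiacetal carbon (future C2); it stabilises the C5 radical, masks the C2 aldehyde and ends as the free C5–OH, while the cis-fused dioxolane on O3/O4 steers the radical face.
- 5 comes in four steps from diacetone-D-mannose, which supplies C2–C5 and the C3/C4 stereocentres; the tetrahydrofuran and dioxolane rings are bought with the sugar and removed in steps 5 and 7.

Key step: step 5

Remark on the chemistry: lactols 5 and 7 are anomeric mixtures (anomeric carbon drawn without configuration; 7 is also a mixture at the phosphonate carbon), which is harmless because both carbons become sp2 in step 5; compounds 1, 6, 9 and 14 are taken as purchasable.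

**Step 1**
Reactants: 1 2,3:5,6-di-O-isopropylidene-α-D-mannofuranose
Product: 2 benzyl 2,3:5,6-di-O-isopropylidene-α-D-mannofuranoside
Conditions: NaH, BnBr, DMF, 0 °C to rt
Reagents that add atoms: benzyl bromide, BrCc1ccccc1
Why: Williamson O-alkylation of the anomeric alkoxide should put the benzyl group on the exo face, trans to the 2,3-dioxolane, and it only masks the lactol, so its configuration is of no consequence.

**Step 2**
Reactants: 2 benzyl 2,3:5,6-di-O-isopropylidene-α-D-mannofuranoside
Product: 3 benzyl 2,3-O-isopropylidene-α-D-lyxo-pentodialdo-1,4-furanoside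
Conditions: H5IO6, EtOAc, rt
Reagents that add atoms: none
Why: Periodic acid should hydrolyse the more labile terminal 5,6-acetonide selectively and cleave the freed glycol in the same flask (Malaprade glycol cleavage), leaving the cis-fused 2,3-acetonide and the glycoside intact.

**Step 3**
Reactants: 3 benzyl 2,3-O-isopropylidene-α-D-lyxo-pentodialdo-1,4-furanoside
Product: 4 benzyl 2,3-O-isopropylidene-α-D-lyxofuranosiduronic acid
Conditions: NaClO2, NaH2PO4, 2-methyl-2-butene, t-BuOH/H2O, 0 °C to rt
Reagents that add atoms: sodium chlorite, [Na+].[O-]Cl=O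
Why: Pinnick oxidation should take the aldehyde to the acid under buffered conditions that the acetals tolerate, and any epimerisation at the carboxyl-bearing carbon is harmless because this centre becomes a radical in step 5.

**Step 4**
Reactants: 4 benzyl 2,3-O-isopropylidene-α-D-lyxofuranosiduronic acid
Product: 5 2,3-O-isopropylidene-D-lyxofuranuronic acid (free lactol)
Conditions: H2 (1 atm), 10% Pd/C, EtOAc, rt
Reagents that add atoms: none
Why: Hydrogenolysis of the anomeric benzyl ether should free the lactol without touching the acetonide or the acid.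

**Step 5**
Reactants: 5 2,3-O-isopropylidene-D-lyxofuranuronic acid (free lactol); 6 trimethyl 2-phosphonoacrylate (methyl 2-(dimethoxyphosphoryl)prop-2-enoate)
Product: 8 methyl 3,4-O-isopropylidene-5-epi-shikimate, via lactol phosphonate 7 (not isolated)
Conditions: 6 (1.2 equiv), 4CzIPN (2,4,5,6-tetra(carbazol-9-yl)benzene-1,3-dicarbonitrile, 2 mol %), K2HPO4 (1.0 equiv), degassed DMF, 450 nm LEDs, rt; then Cs2CO3 (2.0 equiv), same flask, 0 °C to rt
Reagents that add atoms: none
Why: Proposed new method: the excited photocatalyst should oxidise the C5 carboxylate of 5, CO2 is lost, the ring-oxygen-stabilised C5 radical adds to the CH2 terminus of 6 (C5–C6 bond) and the reduced photocatalyst returns the electron to the electrophilic adduct radical (radical-polar crossover) to give phosphonate 7, whose carbanion carbon (C1), once Cs2CO3 is added, attacks the aldehyde carbon (C2) released from the lactol and expels phosphate through the oxaphosphetane, so that the ring closes as the C1=C2 double bond. The closest known reaction types are the photoredox decarboxylative Giese addition of α-alkoxy (furanosiduronic) acids, the base-mediated Michael addition/intramolecular Horner–Wadsworth–Emmons annulation of 2-phosphonoacrylates, and the HWE ring closure of sugar lactol phosphonates to shikimates; what is new is their fusion in one flask on an unprotected lactol acid. The only ring closed is the cyclohexene, by 6-exo-trig addition of the phosphonate carbanion to the aldehyde followed by syn elimination, while the tetrahydrofuran ring opens and its oxygen becomes the free C5 hydroxyl. The one new stereocentre, C5, is fixed in the radical addition, which should occur on the convex face of the cis-fused bicycle, anti to the dioxolane, and so gives the 5S (5-epi) configuration on purpose for inversion in step 6; C3 and C4 come unchanged from D-mannose and the phosphonate carbon ends as sp2 C1. The step needs radical generation only at C5 (one carboxylate; the aldehyde is masked as lactol, so it neither traps radicals nor olefinates intermolecularly), attack at the unsubstituted alkene terminus of 6 (polarity matching of the nucleophilic α-oxy radical) and intramolecular over intermolecular olefination (low stationary aldehyde concentration, six-membered ring).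

**Step 6**
Reactants: 8 methyl 3,4-O-isopropylidene-5-epi-shikimate; 9 (S)-3-methylpentanoic acid
Product: 10 methyl 3,4-O-isopropylidene-5-O-[(3S)-3-methylpentanoyl]shikimate
Conditions: PPh3, DIAD, toluene, 0 °C to rt
Reagents that add atoms: none
Why: In this Mitsunobu esterification the carboxylate should displace the C5 alkoxyphosphonium by SN2 from the open face anti to the dioxolane, which inverts C5 from S to R (natural shikimate configuration) and installs the ester in the same step.

**Step 7**
Reactants: 10 methyl 3,4-O-isopropylidene-5-O-[(3S)-3-methylpentanoyl]shikimate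
Product: 11 methyl 5-O-[(3S)-3-methylpentanoyl]shikimate
Conditions: TFA/H2O (9:1), 0 °C
Reagents that add atoms: none
Why: Acid-catalysed acetal hydrolysis should remove the isopropylidene group, while the esters survive brief cold aqueous acid and acyl migration is slow without base.

**Step 8**
Reactants: 11 methyl 5-O-[(3S)-3-methylpentanoyl]shikimate
Product: 13 methyl 3-O-acetyl-5-O-[(3S)-3-methylpentanoyl]shikimate, via cyclic orthoester 12 (not isolated)
Conditions: MeC(OMe)3, CSA (cat.), CH2Cl2, rt; then AcOH/H2O (4:1), rt
Reagents that add atoms: trimethyl orthoacetate, CC(OC)(OC)OC; water, O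
Why: Cyclic orthoester formation on the cis-3,4-diol and mild acid opening should place the acetate on the pseudoaxial allylic O3 and leave the equatorial O4–H free, following the stereoelectronically controlled collapse of the hemiorthoester (axial ester, equatorial alcohol).

**Step 9**
Reactants: 13 methyl 3-O-acetyl-5-O-[(3S)-3-methylpentanoyl]shikimate; 14 (R)-2-methylbutanoic acid
Product: 15 methyl 3-O-acetyl-4-O-[(2R)-2-methylbutanoyl]-5-O-[(3S)-3-methylpentanoyl]shikimate (CNP0188172.1)
Conditions: DCC, DMAP (cat.), CH2Cl2, 0 °C to rt
Reagents that add atoms: none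
Why: Steglich esterification should acylate the remaining C4 hydroxyl with retention at all centres, low temperature and catalytic DMAP being chosen to limit acetyl migration and epimerisation α to the activated carboxyl.

**Compound list**

1 | 2,3:5,6-di-O-isopropylidene-α-D-mannofuranose (diacetone-D-mannose) | CC1(C)OC[C@@H](O1)[C@H]1O[C@H](O)[C@H]2OC(C)(C)O[C@@H]12 | starting material
2 | benzyl 2,3:5,6-di-O-isopropylidene-α-D-mannofuranoside | CC1(C)OC[C@@H](O1)[C@H]1O[C@H](OCc3ccccc3)[C@H]2OC(C)(C)O[C@@H]12 | intermediate
3 | benzyl 2,3-O-isopropylidene-α-D-lyxo-pentodialdo-1,4-furanoside (C5 aldehyde) | O=C[C@H]1O[C@H](OCc3ccccc3)[C@H]2OC(C)(C)O[C@@H]12 | intermediate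
4 | benzyl 2,3-O-isopropylidene-α-D-lyxofuranosiduronic acid | OC(=O)[C@H]1O[C@H](OCc3ccccc3)[C@H]2OC(C)(C)O[C@@H]12 | intermediate
5 | 2,3-O-isopropylidene-D-lyxofuranuronic acid (free lactol, mixture of anomers) | OC(=O)[C@H]1OC(O)[C@H]2OC(C)(C)O[C@@H]12 | intermediate
6 | trimethyl 2-phosphonoacrylate (methyl 2-(dimethoxyphosphoryl)prop-2-enoate) | C=C(C(=O)OC)P(=O)(OC)OC | starting material
7 | 5-deoxy-5-C-[(dimethoxyphosphoryl)(methoxycarbonyl)methyl]-2,3-O-isopropylidene-L-ribofuranose (lactol phosphonate; new chain trans to the dioxolane) | COC(=O)C(C[C@@H]1OC(O)[C@H]2OC(C)(C)O[C@@H]12)P(=O)(OC)OC | intermediate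
8 | methyl 3,4-O-isopropylidene-5-epi-shikimate (3R,4S,5S; 5-OH cis to the dioxolane oxygens) | O[C@H]1CC(C(=O)OC)=C[C@H]2OC(C)(C)O[C@@H]12 | intermediate
9 | (S)-3-methylpentanoic acid | CC[C@H](C)CC(=O)O | starting material
10 | methyl 3,4-O-isopropylidene-5-O-[(3S)-3-methylpentanoyl]shikimate (natural 5R configuration) | CC[C@H](C)CC(=O)O[C@@H]1CC(C(=O)OC)=C[C@H]2OC(C)(C)O[C@@H]12 | intermediate
11 | methyl 5-O-[(3S)-3-methylpentanoyl]shikimate (3,4-diol) | CC[C@H](C)CC(=O)O[C@@H]1CC(C(=O)OC)=C[C@@H](O)[C@H]1O | intermediate
12 | methyl 3,4-O-(1-methoxyethylidene)-5-O-[(3S)-3-methylpentanoyl]shikimate (cyclic orthoester, mixture at the orthoester carbon) | CC[C@H](C)CC(=O)O[C@@H]1CC(C(=O)OC)=C[C@H]2OC(C)(OC)O[C@@H]12 | intermediate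
13 | methyl 3-O-acetyl-5-O-[(3S)-3-methylpentanoyl]shikimate (4-OH free) | CC[C@H](C)CC(=O)O[C@@H]1CC(C(=O)OC)=C[C@@H](OC(C)=O)[C@H]1O | intermediate
14 | (R)-2-methylbutanoic acid | CC[C@@H](C)C(=O)O | starting material
15 | methyl 3-O-acetyl-4-O-[(2R)-2-methylbutanoyl]-5-O-[(3S)-3-methylpentanoyl]shikimate (CNP0188172.1) | CC[C@H](C)CC(=O)O[C@@H]1CC(C(=O)OC)=C[C@@H](OC(C)=O)[C@H]1OC(=O)[C@H](C)CC | target

**Totals**

Total step count: 9. Longest linear sequence: 9 steps (1 to 15).

**Steps most likely to fail**

Step 5 (proposed new method). The free hemiacetal hydroxyl or the carboxylate may add to the very electrophilic acceptor (oxa-Michael), the acceptor may oligomerise, the carbanion may be protonated without the ring closing, or the basic stage may cause epimerisation or β-elimination next to the unmasked aldehyde. The fallback separates the events with the anomeric centre protected and uses known reaction classes. It sets out from acid 4: photoredox decarboxylative Giese addition to 6 (4CzIPN, K2HPO4, DMF, 450 nm) should give, again anti to the dioxolane, benzyl 5-deoxy-5-C-[(dimethoxyphosphoryl)(methoxycarbonyl)methyl]-2,3-O-isopropylidene-β-L-ribofuranoside F1. Hydrogenolysis (H2, 10% Pd/C, EtOAc) then frees lactol phosphonate 7, now isolated, and NaH in THF (or NaOMe in MeOH) effects the intramolecular HWE olefination of the lactol. The fallback comes back to the route at 8.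

Step 6. The activated C5 oxygen may be lost by E2 elimination towards the conjugated diene (and on to an aromatic ester), or the weakly acidic aliphatic acid may be activated too slowly so that the hydrazide is acylated instead. The fallback avoids any substitution at C5 by taking the natural C5 configuration directly from C4 of the sugar. It sets out from aldehyde 3:
- NaBH4 in MeOH should give benzyl 2,3-O-isopropylidene-α-D-lyxofuranoside F2.
- Tf2O/pyridine gives its 5-O-triflate F3.
- The sodium salt of trimethyl phosphonoacetate (NaH, 18-crown-6, DMF) displaces the primary triflate to give benzyl 5-deoxy-5-C-[(dimethoxyphosphoryl)(methoxycarbonyl)methyl]-2,3-O-isopropylidene-α-D-lyxofuranoside F4.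
- Hydrogenolysis (H2, 10% Pd/C) frees the lactol 5-deoxy-5-C-[(dimethoxyphosphoryl)(methoxycarbonyl)methyl]-2,3-O-isopropylidene-D-lyxofuranose F5.
- NaOMe in MeOH closes the ring by intramolecular HWE olefination to methyl 3,4-O-isopropylidene shikimate F6, with the natural 5R hydroxyl.
- Steglich esterification of F6 with 9 (DCC, DMAP, CH2Cl2), with retention, comes back to the route at 10.

Step 9. The C3 acetate may migrate to the neighbouring cis C4 oxygen under DMAP before the hindered, doubly flanked C4 hydroxyl is acylated, which would scramble the ester positions; a wrong sense of orthoester opening in step 8 would have the same effect, and the activated α-branched acid may partly epimerise. The fallback changes the order of acylation so that no acetate is present when C4 is esterified. It sets out from diol 11: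
- TBSCl/imidazole in DMF at low temperature should silylate the more accessible allylic 3-OH to give methyl 3-O-(tert-butyldimethylsilyl)-5-O-[(3S)-3-methylpentanoyl]shikimate F7.
- Esterification of the 4-OH with 14 (DCC, DMAP) gives methyl 3-O-(tert-butyldimethylsilyl)-4-O-[(2R)-2-methylbutanoyl]-5-O-[(3S)-3-methylpentanoyl]shikimate F8.
- HF·pyridine in THF (acidic, to suppress migration) gives methyl 4-O-[(2R)-2-methylbutanoyl]-5-O-[(3S)-3-methylpentanoyl]shikimate F9.
- Ac2O/pyridine acetylates the 3-OH, and the fallback comes back to the route at 15.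

**Further compounds**

F1 | step 5 | benzyl 5-deoxy-5-C-[(dimethoxyphosphoryl)(methoxycarbonyl)methyl]-2,3-O-isopropylidene-β-L-ribofuranoside | COC(=O)C(C[C@@H]1O[C@H](OCc3ccccc3)[C@H]2OC(C)(C)O[C@@H]12)P(=O)(OC)OC
F2 | step 6 | benzyl 2,3-O-isopropylidene-α-D-lyxofuranoside | OC[C@H]1O[C@H](OCc3ccccc3)[C@H]2OC(C)(C)O[C@@H]12
F3 | step 6 | benzyl 2,3-O-isopropylidene-5-O-(trifluoromethylsulfonyl)-α-D-lyxofuranoside | FC(F)(F)S(=O)(=O)OC[C@H]1O[C@H](OCc3ccccc3)[C@H]2OC(C)(C)O[C@@H]12
F4 | step 6 | benzyl 5-deoxy-5-C-[(dimethoxyphosphoryl)(methoxycarbonyl)methyl]-2,3-O-isopropylidene-α-D-lyxofuranoside | COC(=O)C(C[C@H]1O[C@H](OCc3ccccc3)[C@H]2OC(C)(C)O[C@@H]12)P(=O)(OC)OC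
F5 | step 6 | 5-deoxy-5-C-[(dimethoxyphosphoryl)(methoxycarbonyl)methyl]-2,3-O-isopropylidene-D-lyxofuranose (lactol) | COC(=O)C(C[C@H]1OC(O)[C@H]2OC(C)(C)O[C@@H]12)P(=O)(OC)OC
F6 | step 6 | methyl 3,4-O-isopropylidene shikimate (3R,4S,5R) | O[C@@H]1CC(C(=O)OC)=C[C@H]2OC(C)(C)O[C@@H]12
F7 | step 9 | methyl 3-O-(tert-butyldimethylsilyl)-5-O-[(3S)-3-methylpentanoyl]shikimate | CC[C@H](C)CC(=O)O[C@@H]1CC(C(=O)OC)=C[C@@H](O[Si](C)(C)C(C)(C)C)[C@H]1O
F8 | step 9 | methyl 3-O-(tert-butyldimethylsilyl)-4-O-[(2R)-2-methylbutanoyl]-5-O-[(3S)-3-methylpentanoyl]shikimate | CC[C@H](C)CC(=O)O[C@@H]1CC(C(=O)OC)=C[C@@H](O[Si](C)(C)C(C)(C)C)[C@H]1OC(=O)[C@H](C)CC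
F9 | step 9 | methyl 4-O-[(2R)-2-methylbutanoyl]-5-O-[(3S)-3-methylpentanoyl]shikimate | CC[C@H](C)CC(=O)O[C@@H]1CC(C(=O)OC)=C[C@@H](O)[C@H]1OC(=O)[C@H](C)CC
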